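**Assumption:** the SMILES is taken as definitive, i.e. the (3R,5E,7S) diarylheptanoid unit (C7 = the diaryl-substituted carbon) on C3' of an E-chalcone; (R)-but-3-en-2-ol and (S)-BINOL are bought as single enantiomers.

## Retrosynthetic overview

1. Chalcone last: Claisen–Schmidt condensation of the ring A acetyl group with benzaldehyde, which also frees the two acetylated phenols.
2. C5=C6: cross-metathesis of a propenyl arene with an (R)-1-aryl-hex-5-en-3-ol (C3 from a Keck allylation of a Heck-derived 3-arylpropanal).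
3. Key step, C7–ring A bond and C7 stereocentre: aromatic Claisen rearrangement of an aryl (S)-1-methyl-3-arylallyl ether. The [3,3] shift dearomatises ring A to an ortho-dienone, transfers chirality from C–O to C–C, then re-aromatises.
4. Ether: Mitsunobu inversion of an (R,E)-4-arylbut-3-en-2-ol (4-acetoxystyrene + (R)-but-3-en-2-ol by cross-metathesis) at the 4-OH of 2',4'-dihydroxy-6'-methoxyacetophenone.
5. No ring is built: all three benzene rings are bought; ring A is broken and restored in the key step.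

## Route

Step 1
Reactants: 1 4-acetoxystyrene (4-ethenylphenyl acetate); 2 (R)-but-3-en-2-ol
Product: 3 4-[(1E,3R)-3-hydroxybut-1-en-1-yl]phenyl acetate
Conditions: second-generation Hoveyda–Grubbs catalyst (2 mol %), 1 (2.5 equiv), CH2Cl2, 40 °C
Reagents that add atoms: none
Why: Olefin cross-metathesis of a styrene with a secondary allylic alcohol is an E-selective pairing that releases ethene and does not touch the carbinol centre, so 3 keeps the (R) configuration of the chiral-pool alcohol.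

Step 2
Reactants: 3 4-[(1E,3R)-3-hydroxybut-1-en-1-yl]phenyl acetate; 4 1-(2,4-dihydroxy-6-methoxyphenyl)ethanone
Product: 5 4-[(1E,3S)-3-(4-acetyl-3-hydroxy-5-methoxyphenoxy)but-1-en-1-yl]phenyl acetate
Conditions: PPh3, DIAD, THF, 0 °C to rt
Reagents that add atoms: none
Why: Mitsunobu reaction, in which only the non-chelated, more acidic 4-OH of 4 (para to the acetyl group) is engaged and its phenoxide displaces the oxyphosphonium of 3 by SN2 with inversion, giving the (S)-aryl ether.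

Step 3
Reactants: 5 4-[(1E,3S)-3-(4-acetyl-3-hydroxy-5-methoxyphenoxy)but-1-en-1-yl]phenyl acetate
Product: 7 4-[(1S,2E)-1-(3-acetyl-2,6-dihydroxy-4-methoxyphenyl)but-2-en-1-yl]phenyl acetate, via ortho-dienone 6 (not isolated)
Conditions: Eu(fod)3 [europium tris(6,6,7,7,8,8,8-heptafluoro-2,2-dimethyloctane-3,5-dionate)] (10 mol %), CHCl3, 60 °C, dark
Reagents that add atoms: none
Why: Aromatic Claisen rearrangement ([3,3]-sigmatropic shift) through a chair transition state with the methyl group equatorial breaks the aromaticity of ring A to give dienone 6 and transfers the C–O stereocentre suprafacially to the new diaryl-substituted carbon (S, with an E-propenyl group), while the chelated 2-OH···O=C hydrogen bond fixes the C3=C4 double bond so that migration goes to C3 between the two oxygens before 6 enolises back to the arene.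

Step 4
Reactants: 8 4-iodophenyl acetate; 9 allyl alcohol (prop-2-en-1-ol)
Product: 11 4-(3-oxopropyl)phenyl acetate, via enol 10 (not isolated)
Conditions: Pd(OAc)2 (2 mol %), Bu4NCl, NaHCO3, DMF, 45 °C
Reagents that add atoms: none
Why: Heck reaction under Jeffery conditions, in which the aryl group adds to the terminal carbon of allyl alcohol and β-hydride elimination towards the carbinol gives enol 10, which tautomerises to the aldehyde while the aryl acetate survives the mild base.

Step 5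
Reactants: 11 4-(3-oxopropyl)phenyl acetate
Product: 13 4-[(3R)-3-hydroxyhex-5-en-1-yl]phenyl acetate, via tributylstannyl ether 12 (not isolated)
Conditions: Ti(OiPr)4 (10 mol %), (S)-BINOL (20 mol %), 4 Å MS, CH2Cl2, −20 °C; aq NaHCO3 work-up
Reagents that add atoms: allyltributylstannane, C=CC[Sn](CCCC)(CCCC)CCCC
Why: Keck asymmetric allylation, in which the (S)-BINOL titanium Lewis acid directs allyl transfer from tin to the Si face of the aldehyde and so sets the (R)-carbinol (as stannyl ether 12, hydrolysed on work-up).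

Step 6
Reactants: 7 4-[(1S,2E)-1-(3-acetyl-2,6-dihydroxy-4-methoxyphenyl)but-2-en-1-yl]phenyl acetate; 13 4-[(3R)-3-hydroxyhex-5-en-1-yl]phenyl acetate
Product: 14 4-[(3R,5E,7S)-7-(3-acetyl-2,6-dihydroxy-4-methoxyphenyl)-7-(4-acetoxyphenyl)-3-hydroxyhept-5-en-1-yl]phenyl acetate
Conditions: second-generation Hoveyda–Grubbs catalyst (2 × 5 mol %), 13 (3 equiv), 1,4-benzoquinone (20 mol %), CH2Cl2, 40 °C, argon sparge
Reagents that add atoms: none
Why: Olefin cross-metathesis between the terminal alkene of 13 and the propenyl group of 7 expels propene and gives the E-disubstituted alkene, with benzoquinone suppressing ruthenium hydride migration of the double bond towards the doubly benzylic centre, so neither stereocentre is involved.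

Step 7
Reactants: 14 4-[(3R,5E,7S)-7-(3-acetyl-2,6-dihydroxy-4-methoxyphenyl)-7-(4-acetoxyphenyl)-3-hydroxyhept-5-en-1-yl]phenyl acetate; 15 benzaldehyde
Product: 18 target, via deacetylated methyl ketone 16 (not isolated), via aldol adduct 17 (not isolated)
Conditions: 15 (3 equiv), KOH (50% aq, 20 equiv), EtOH, rt, 48 h, Ar, dark; then cold 1 M HCl to pH 5
Reagents that add atoms: none
Why: Claisen–Schmidt condensation, in which hydroxide first cleaves both aryl acetates (16), the methyl ketone enolate adds to benzaldehyde (17) and E1cB dehydration gives the E-chalcone, the basic medium keeping the 2'-phenoxide from closing to the flavanone and leaving both sp3 stereocentres untouched.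

## Compound list

1 | 4-acetoxystyrene (4-ethenylphenyl acetate) | CC(=O)Oc1ccc(C=C)cc1 | starting material
2 | (R)-but-3-en-2-ol | C[C@@H](O)C=C | starting material
3 | 4-[(1E,3R)-3-hydroxybut-1-en-1-yl]phenyl acetate | C[C@@H](O)/C=C/c1ccc(OC(C)=O)cc1 | intermediate
4 | 1-(2,4-dihydroxy-6-methoxyphenyl)ethanone | CC(=O)c1c(O)cc(O)cc1OC | starting material
5 | 4-[(1E,3S)-3-(4-acetyl-3-hydroxy-5-methoxyphenoxy)but-1-en-1-yl]phenyl acetate | CC(=O)c1c(O)cc(O[C@@H](C)/C=C/c2ccc(OC(C)=O)cc2)cc1OC | intermediate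
6 | ortho-dienone, 4-[(1R,2E)-1-[(1R)-3-acetyl-2-hydroxy-4-methoxy-6-oxocyclohexa-2,4-dien-1-yl]but-2-en-1-yl]phenyl acetate (same spatial arrangement at the benzylic carbon as in 7; the descriptor changes only through priorities) | CC(=O)C1=C(O)[C@@H]([C@@H](/C=C/C)c2ccc(OC(C)=O)cc2)C(=O)C=C1OC | intermediate (not isolated)
7 | 4-[(1S,2E)-1-(3-acetyl-2,6-dihydroxy-4-methoxyphenyl)but-2-en-1-yl]phenyl acetate | CC(=O)c1c(O)c([C@@H](/C=C/C)c2ccc(OC(C)=O)cc2)c(O)cc1OC | intermediate
8 | 4-iodophenyl acetate | CC(=O)Oc1ccc(I)cc1 | starting material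
9 | allyl alcohol (prop-2-en-1-ol) | C=CCO | starting material
10 | enol, 4-(3-hydroxyprop-2-en-1-yl)phenyl acetate (E/Z mixture, geometry not defined) | CC(=O)Oc1ccc(CC=CO)cc1 | intermediate (not isolated)
11 | 4-(3-oxopropyl)phenyl acetate | CC(=O)Oc1ccc(CCC=O)cc1 | intermediate
12 | 4-[(3R)-3-(tributylstannyloxy)hex-5-en-1-yl]phenyl acetate | C=CC[C@H](O[Sn](CCCC)(CCCC)CCCC)CCc1ccc(OC(C)=O)cc1 | intermediate (not isolated)
13 | 4-[(3R)-3-hydroxyhex-5-en-1-yl]phenyl acetate | C=CC[C@H](O)CCc1ccc(OC(C)=O)cc1 | intermediate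
14 | 4-[(3R,5E,7S)-7-(3-acetyl-2,6-dihydroxy-4-methoxyphenyl)-7-(4-acetoxyphenyl)-3-hydroxyhept-5-en-1-yl]phenyl acetate | CC(=O)c1c(O)c([C@@H](/C=C/C[C@H](O)CCc2ccc(OC(C)=O)cc2)c2ccc(OC(C)=O)cc2)c(O)cc1OC | intermediate
15 | benzaldehyde | O=Cc1ccccc1 | starting material
16 | 1-[2,4-dihydroxy-3-[(1S,2E,5R)-5-hydroxy-1,7-bis(4-hydroxyphenyl)hept-2-en-1-yl]-6-methoxyphenyl]ethanone | CC(=O)c1c(O)c([C@@H](/C=C/C[C@H](O)CCc2ccc(O)cc2)c2ccc(O)cc2)c(O)cc1OC | intermediate (not isolated)
17 | 1-[2,4-dihydroxy-3-[(1S,2E,5R)-5-hydroxy-1,7-bis(4-hydroxyphenyl)hept-2-en-1-yl]-6-methoxyphenyl]-3-hydroxy-3-phenylpropan-1-one (both epimers at the new carbinol carbon) | O=C(CC(O)c1ccccc1)c1c(O)c([C@@H](/C=C/C[C@H](O)CCc2ccc(O)cc2)c2ccc(O)cc2)c(O)cc1OC | intermediate (not isolated)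
18 | (2E)-1-[2,4-dihydroxy-3-[(1S,2E,5R)-5-hydroxy-1,7-bis(4-hydroxyphenyl)hept-2-en-1-yl]-6-methoxyphenyl]-3-phenylprop-2-en-1-one | COc1cc(O)c([C@@H](/C=C/C[C@H](O)CCc2ccc(O)cc2)c2ccc(O)cc2)c(O)c1C(=O)/C=C/c1ccccc1 | target

## Step count

Total: 7 steps. Longest linear sequence: 5 steps (1 → 2 → 3 → 6 → 7); the second branch is 4 → 5 → 6 → 7.

## Three steps most likely to fail, with fallbacks

**Step 3 (Claisen shift).** Risks: migration to C5 instead of C3; heterolysis of the allylic C–O bond (the para-acyl phenoxide is a good leaving group), which would give crossover or [1,3] products and erode chirality transfer; and a minor Z-propenyl product from the axial-methyl transition state, which carries the opposite C7 configuration and has to be removed at 7 before metathesis erases the geometric label. The fallback sets out from 4 and comes back at 7. TBSCl and imidazole in DMF silylate only the non-chelated 4-hydroxyl of 4 to give 1-[4-(tert-butyldimethylsilyloxy)-2-hydroxy-6-methoxyphenyl]ethanone F1. Mitsunobu coupling of its chelated 2-hydroxyl with 3 (PPh3, DIAD, PhMe, rt) gives, with inversion, 4-[(1E,3S)-3-[2-acetyl-5-(tert-butyldimethylsilyloxy)-3-methoxyphenoxy]but-1-en-1-yl]phenyl acetate F2. Its ether oxygen has a single free ortho carbon and sits next to the carbonyl group, so the [3,3] shift (Eu(fod)3, CHCl3, 60 °C, or xylene, 140 °C) can only give 4-[(1S,2E)-1-[3-acetyl-6-(tert-butyldimethylsilyloxy)-2-hydroxy-4-methoxyphenyl]but-2-en-1-yl]phenyl acetate F3, with the same suprafacial chirality transfer. KHF2 in MeOH cleaves the aryl silyl ether without touching the acetate and gives 7.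

**Step 6 (cross-metathesis).** Risk: a hindered internal alkene beside a diaryl-substituted carbon flanked by two phenols, with low conversion, E/Z mixtures or double-bond migration. The fallback sets out from 3 (using 11 and 4) and comes back at 14; it puts the whole chain on the allylic alcohol first, so that the Claisen shift itself creates the 5E double bond.
- MnO2 in CH2Cl2 oxidises 3 to 4-[(1E)-3-oxobut-1-en-1-yl]phenyl acetate F4.
- Its enol borinate ((+)-Ipc2BCl, Et3N, Et2O, −78 °C; the antipodal reagent if the facial sense proves opposite) adds to 11 to give 4-[(1E,5R)-7-(4-acetoxyphenyl)-5-hydroxy-3-oxohept-1-en-1-yl]phenyl acetate F5.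
- TBSOTf and 2,6-lutidine give 4-[(1E,5R)-7-(4-acetoxyphenyl)-5-(tert-butyldimethylsilyloxy)-3-oxohept-1-en-1-yl]phenyl acetate F6.
- (S)-2-methyl-CBS-oxazaborolidine with catecholborane (PhMe, −78 °C) reduces the enone carbonyl to 4-[(1E,3R,5R)-7-(4-acetoxyphenyl)-5-(tert-butyldimethylsilyloxy)-3-hydroxyhept-1-en-1-yl]phenyl acetate F7.
- Mitsunobu coupling with 4 inverts the allylic centre and gives 4-[(1E,3S,5R)-3-(4-acetyl-3-hydroxy-5-methoxyphenoxy)-7-(4-acetoxyphenyl)-5-(tert-butyldimethylsilyloxy)hept-1-en-1-yl]phenyl acetate F8.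
- The Eu(fod)3-catalysed Claisen shift gives 4-[(3R,5E,7S)-7-(3-acetyl-2,6-dihydroxy-4-methoxyphenyl)-7-(4-acetoxyphenyl)-3-(tert-butyldimethylsilyloxy)hept-5-en-1-yl]phenyl acetate F9.
- HF·pyridine in THF removes the silyl ether and gives 14.

**Step 7 (Claisen–Schmidt condensation on the unprotected polyphenol).** Risk: the twice-deprotonated, di-ortho-substituted ketone condenses slowly, benzaldehyde is lost to Cannizzaro reaction, and the 2'-hydroxychalcone can close to the flavanone on acidification. The fallback sets out from 4 (using 15, 3 and 13) and comes back at 18; it builds the chalcone first on the simple ketone. KOH in EtOH condenses 4 with 15 to cardamonin F10 (also a catalogue compound). Mitsunobu coupling with 3 gives 4-[(1E,3S)-3-{3-hydroxy-5-methoxy-4-[(2E)-3-phenylprop-2-enoyl]phenoxy}but-1-en-1-yl]phenyl acetate F11. The Claisen shift (Eu(fod)3, CHCl3, 60 °C, dark) gives 4-[(1S,2E)-1-{2,6-dihydroxy-4-methoxy-3-[(2E)-3-phenylprop-2-enoyl]phenyl}but-2-en-1-yl]phenyl acetate F12. Cross-metathesis with 13 under the conditions of step 6 gives the target's di-O-acetate F13. K2CO3 in MeOH (rt, 30 min) removes both acetates and gives 18.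

## Further compounds

F1 | step 3 | 1-[4-(tert-butyldimethylsilyloxy)-2-hydroxy-6-methoxyphenyl]ethanone | CC(=O)c1c(O)cc(O[Si](C)(C)C(C)(C)C)cc1OC
F2 | step 3 | 4-[(1E,3S)-3-[2-acetyl-5-(tert-butyldimethylsilyloxy)-3-methoxyphenoxy]but-1-en-1-yl]phenyl acetate | CC(=O)c1c(O[C@@H](C)/C=C/c2ccc(OC(C)=O)cc2)cc(O[Si](C)(C)C(C)(C)C)cc1OC
F3 | step 3 | 4-[(1S,2E)-1-[3-acetyl-6-(tert-butyldimethylsilyloxy)-2-hydroxy-4-methoxyphenyl]but-2-en-1-yl]phenyl acetate | CC(=O)c1c(O)c([C@@H](/C=C/C)c2ccc(OC(C)=O)cc2)c(O[Si](C)(C)C(C)(C)C)cc1OC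
F4 | step 6 | 4-[(1E)-3-oxobut-1-en-1-yl]phenyl acetate | CC(=O)/C=C/c1ccc(OC(C)=O)cc1
F5 | step 6 | 4-[(1E,5R)-7-(4-acetoxyphenyl)-5-hydroxy-3-oxohept-1-en-1-yl]phenyl acetate | CC(=O)Oc1ccc(/C=C/C(=O)C[C@H](O)CCc2ccc(OC(C)=O)cc2)cc1
F6 | step 6 | 4-[(1E,5R)-7-(4-acetoxyphenyl)-5-(tert-butyldimethylsilyloxy)-3-oxohept-1-en-1-yl]phenyl acetate | CC(=O)Oc1ccc(/C=C/C(=O)C[C@H](O[Si](C)(C)C(C)(C)C)CCc2ccc(OC(C)=O)cc2)cc1
F7 | step 6 | 4-[(1E,3R,5R)-7-(4-acetoxyphenyl)-5-(tert-butyldimethylsilyloxy)-3-hydroxyhept-1-en-1-yl]phenyl acetate | CC(=O)Oc1ccc(/C=C/[C@H](O)C[C@H](O[Si](C)(C)C(C)(C)C)CCc2ccc(OC(C)=O)cc2)cc1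
F8 | step 6 | 4-[(1E,3S,5R)-3-(4-acetyl-3-hydroxy-5-methoxyphenoxy)-7-(4-acetoxyphenyl)-5-(tert-butyldimethylsilyloxy)hept-1-en-1-yl]phenyl acetate | CC(=O)c1c(O)cc(O[C@@H](C[C@H](O[Si](C)(C)C(C)(C)C)CCc2ccc(OC(C)=O)cc2)/C=C/c2ccc(OC(C)=O)cc2)cc1OC
F9 | step 6 | 4-[(3R,5E,7S)-7-(3-acetyl-2,6-dihydroxy-4-methoxyphenyl)-7-(4-acetoxyphenyl)-3-(tert-butyldimethylsilyloxy)hept-5-en-1-yl]phenyl acetate | CC(=O)c1c(O)c([C@@H](/C=C/C[C@H](O[Si](C)(C)C(C)(C)C)CCc2ccc(OC(C)=O)cc2)c2ccc(OC(C)=O)cc2)c(O)cc1OC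
F10 | step 7 | cardamonin, (2E)-1-(2,4-dihydroxy-6-methoxyphenyl)-3-phenylprop-2-en-1-one | COc1cc(O)cc(O)c1C(=O)/C=C/c1ccccc1
F11 | step 7 | 4-[(1E,3S)-3-{3-hydroxy-5-methoxy-4-[(2E)-3-phenylprop-2-enoyl]phenoxy}but-1-en-1-yl]phenyl acetate | COc1cc(O[C@@H](C)/C=C/c2ccc(OC(C)=O)cc2)cc(O)c1C(=O)/C=C/c1ccccc1
F12 | step 7 | 4-[(1S,2E)-1-{2,6-dihydroxy-4-methoxy-3-[(2E)-3-phenylprop-2-enoyl]phenyl}but-2-en-1-yl]phenyl acetate | COc1cc(O)c([C@@H](/C=C/C)c2ccc(OC(C)=O)cc2)c(O)c1C(=O)/C=C/c1ccccc1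
F13 | step 7 | di-O-acetate of the target (both 4-hydroxyphenyl groups as acetates) | COc1cc(O)c([C@@H](/C=C/C[C@H](O)CCc2ccc(OC(C)=O)cc2)c2ccc(OC(C)=O)cc2)c(O)c1C(=O)/C=C/c1ccccc1
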